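Ring B (B1 bridge-bearing carbon, B2 OH, B3 butanoyl, B4 OH, B5 CH3, B6 OCH3) alternates carbon and oxygen substituents around the ring, and the route exploits this by disconnecting it into a four-carbon and a two-carbon unit. A racemic 3-methoxy-2-methylcyclobutenone that carries the tribenzyl-protected ring A on its sp3 carbon supplies B1, B2, B5 and B6; (triisopropylsiloxy)ethyne supplies B3 and B4. One thermal pericyclic cascade forms B2–B3, B4–B5 and B1–B2 and closes ring B with the B6 methyl ether already in place, so no selective O-methylation is needed. Desilylation, butanoylation at B3 and hydrogenolysis finish the synthesis.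

Key step: step 9

Remarks on the chemistry:
- (Triisopropylsiloxy)ethyne is not assumed to be a stock chemical; steps 7 and 8 make it from ethynyltrimethylsilane.
- The target is achiral. Compounds 14, 15, 22 and 24 are racemic, and none of their centres survives aromatisation.
- Ring A is the pentanoyl-bearing ring; ring B is numbered as in the first paragraph.

Step 1
Reactants: 1 2,4,6-trihydroxytoluene; 2 pentanoyl chloride
Product: 3 1-(2,4,6-trihydroxy-3-methylphenyl)pentan-1-one
Conditions: AlCl3 (3.5 equiv), PhNO2/CH2Cl2, 0 °C to rt; ice/aq. HCl work-up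
Reagents that add atoms: none
Why: Friedel–Crafts acylation of an electron-rich phloroglucinol, in which the two unsubstituted ring carbons of 1 are equivalent by symmetry, any O-acylation is funnelled to the C-acyl product under AlCl3 (Fries rearrangement) and the first acyl group deactivates the ring towards a second one.

Step 2
Reactants: 3 1-(2,4,6-trihydroxy-3-methylphenyl)pentan-1-one
Product: 5 2,4,6-trihydroxy-3-methyl-5-pentanoylbenzaldehyde, via iminium chloride 4 (not isolated)
Conditions: POCl3, DMF, EtOAc, 0 °C to rt; then H2O, 60 °C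
Reagents that add atoms: N,N-dimethylformamide, CN(C)C=O; water, O
Why: Vilsmeier–Haack formylation at the only remaining ring CH, which stays strongly activated by two ortho hydroxy groups and one para hydroxy group, with hydrolysis of the iminium salt 4 in the aqueous work-up.

Step 3
Reactants: 5 2,4,6-trihydroxy-3-methyl-5-pentanoylbenzaldehyde
Product: 6 2,4,6-tris(benzyloxy)-3-methyl-5-pentanoylbenzaldehyde
Conditions: BnBr (4 equiv), K2CO3, Bu4NI (cat.), DMF, 60 °C
Reagents that add atoms: benzyl bromide, BrCc1ccccc1
Why: Williamson ether synthesis, in which the carbonyl-stabilised phenoxides react at oxygen in a dipolar aprotic solvent, the fully substituted ring offers no CH position for C-benzylation and heating with excess benzyl bromide also alkylates the hydrogen-bonded hydroxy groups.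

Step 4
Reactants: 6 2,4,6-tris(benzyloxy)-3-methyl-5-pentanoylbenzaldehyde; 7 Meldrum's acid
Product: 10 3-[2,4,6-tris(benzyloxy)-3-methyl-5-pentanoylphenyl]propanoic acid, via arylidene Meldrum's acid 8 (not isolated), via benzyl Meldrum's acid 9 (not isolated)
Conditions: HCO2H/Et3N (5:2 azeotrope), 95 °C
Reagents that add atoms: none
Why: Tandem Knoevenagel condensation, conjugate reduction by formate and solvolysis–decarboxylation of the Meldrum's acid unit in triethylammonium formate, which converts an aryl aldehyde into the 3-arylpropanoic acid in one pot while the hindered aryl ketone and the benzyl ethers are not touched.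

Step 5
Reactants: 10 3-[2,4,6-tris(benzyloxy)-3-methyl-5-pentanoylphenyl]propanoic acid; 11 1-ethoxyprop-1-yne
Product: 14 4-{[2,4,6-tris(benzyloxy)-3-methyl-5-pentanoylphenyl]methyl}-3-ethoxy-2-methylcyclobut-2-en-1-one (racemic), via acid chloride 12 (not isolated), via ketene 13 (not isolated)
Conditions: (COCl)2, DMF (cat.), CH2Cl2, 0 °C to rt, evaporate cold; then slow addition to 11 (3 equiv), Et3N, CH2Cl2, 0 °C to rt
Reagents that add atoms: none
Why: Dehydrochlorination of the acid chloride gives the monoalkylketene 13, which is trapped by excess ynol ether in a thermal ketene–alkyne [2+2] cycloaddition whose regiochemistry follows from bonding of the ketene carbonyl carbon to the nucleophilic methyl-bearing alkyne carbon; the stereocentre C4 forms as a racemate and is erased in step 9.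

Step 6
Reactants: 14 4-{[2,4,6-tris(benzyloxy)-3-methyl-5-pentanoylphenyl]methyl}-3-ethoxy-2-methylcyclobut-2-en-1-one
Product: 15 4-{[2,4,6-tris(benzyloxy)-3-methyl-5-pentanoylphenyl]methyl}-3-methoxy-2-methylcyclobut-2-en-1-one (racemic)
Conditions: p-TsOH (cat.), dry MeOH, 3 Å molecular sieves, rt; Et3N quench
Reagents that add atoms: methanol, CO
Why: Acid-catalysed addition–elimination at the β-carbon of a vinylogous ester (transetherification) driven by the large excess of methanol and run without water so that the cyclobutane-1,3-dione and its ring opening are avoided; a double-bond shift towards C4 would be harmless because both enol ether isomers lead to 26.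

Step 7
Reactants: 16 ethynyltrimethylsilane
Product: 19 1-(triisopropylsiloxy)-2-(trimethylsilyl)ethyne, via lithium acetylide 17 (not isolated), via lithium ynolate 18 (not isolated)
Conditions: n-BuLi, THF, −78 °C; t-BuOOLi (from t-BuOOH and LiN(SiMe3)2), THF, −78 to 0 °C; i-Pr3SiOTf, −78 to 0 °C
Reagents that add atoms: tert-butyl hydroperoxide, CC(C)(C)OO; triisopropylsilyl trifluoromethanesulfonate, CC(C)[Si](OS(=O)(=O)C(F)(F)F)(C(C)C)C(C)C
Why: Oxidation of a lithium acetylide by lithium tert-butyl peroxide gives the ynolate, and the bulky silyl triflate then silylates oxygen because the carbon terminus is blocked by the SiMe3 group (O-silylation of an ynolate to a siloxyalkyne).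

Step 8
Reactants: 19 1-(triisopropylsiloxy)-2-(trimethylsilyl)ethyne
Product: 20 (triisopropylsiloxy)ethyne
Conditions: K2CO3 (cat.), MeOH, 0 °C; pentane extraction, bulb-to-bulb distillation
Reagents that add atoms: none
Why: Base-catalysed methanolysis of the C(sp)–SiMe3 bond (protodesilylation of an alkynylsilane), which is expected to be much faster at the unhindered trimethylsilyl group than attack at the triisopropylsilyl ether.

Step 9
Reactants: 15 4-{[2,4,6-tris(benzyloxy)-3-methyl-5-pentanoylphenyl]methyl}-3-methoxy-2-methylcyclobut-2-en-1-one; 20 (triisopropylsiloxy)ethyne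
Product: 25 1-{2,4,6-tris(benzyloxy)-3-[(2-hydroxy-6-methoxy-5-methyl-4-(triisopropylsilyloxy)phenyl)methyl]-5-methylphenyl}pentan-1-one, via vinylketene 21 (not isolated), via vinylcyclobutenone 22 (not isolated), via dienylketene 23 (not isolated), via cyclohexadienone 24 (not isolated)
Conditions: 20 (3 equiv), toluene, 110 °C, sealed tube, argon
Reagents that add atoms: none
Why: Thermal four-electron electrocyclic opening of 15 gives the 3-methoxy vinylketene 21, whose ketene C=C adds across the siloxyalkyne in a [2+2] cycloaddition to give 22; four-electron conrotatory opening of 22 to the dienylketene 23 and thermal six-electron disrotatory electrocyclisation, which closes ring B by forming B1–B2, give dienone 24, and tautomerisation delivers the phenol. This is a Danheiser benzannulation of a cyclobutenone with a siloxyalkyne, a reaction type that gives resorcinol monosilyl ethers. No stereocentre is created, since the racemic centre of 15 becomes the sp2 carbon B1. The step needs regiocontrol in the [2+2] event, and the polarisation of the partners secures it: the electrophilic ketene carbonyl carbon (future B2) bonds to the nucleophilic CH terminus of the alkyne (future B3) and the methyl-bearing ketene carbon (B5) to the silyloxy carbon (B4). Ring A is fully substituted and carries only benzyl ethers and a hindered aryl ketone, so nothing in it competes for the ketenes, and the alkyne is used in excess because the product phenol could otherwise trap the vinylketene as an ester.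

Step 10
Reactants: 25 1-{2,4,6-tris(benzyloxy)-3-[(2-hydroxy-6-methoxy-5-methyl-4-(triisopropylsilyloxy)phenyl)methyl]-5-methylphenyl}pentan-1-one
Product: 26 1-{2,4,6-tris(benzyloxy)-3-[(2,4-dihydroxy-6-methoxy-5-methylphenyl)methyl]-5-methylphenyl}pentan-1-one
Conditions: Bu4NF, AcOH, THF, 0 °C
Reagents that add atoms: none
Why: Fluoride-induced cleavage of the aryl triisopropylsilyl ether, buffered with acetic acid so that the electron-rich resorcinol is not exposed to air as its phenoxide.

Step 11
Reactants: 26 1-{2,4,6-tris(benzyloxy)-3-[(2,4-dihydroxy-6-methoxy-5-methylphenyl)methyl]-5-methylphenyl}pentan-1-one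
Product: 27 1-{2,4,6-tris(benzyloxy)-3-[(3-butanoyl-2,4-dihydroxy-6-methoxy-5-methylphenyl)methyl]-5-methylphenyl}pentan-1-one
Conditions: (n-PrCO)2O, BF3·OEt2, CH2Cl2, 0 °C to rt; aqueous work-up
Reagents that add atoms: butanoic anhydride, CCCC(=O)OC(=O)CCC
Why: Friedel–Crafts acylation mediated by BF3·OEt2 (any O-acylation is funnelled to carbon by Fries rearrangement) at B3, the only aromatic CH of 26, which lies between two hydroxy groups and para to the methoxy group, while ring A has no free position and its benzyl ethers should tolerate the mild Lewis acid at room temperature.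

Step 12
Reactants: 27 1-{2,4,6-tris(benzyloxy)-3-[(3-butanoyl-2,4-dihydroxy-6-methoxy-5-methylphenyl)methyl]-5-methylphenyl}pentan-1-one
Product: 28 1-{3-[(3-butanoyl-2,4-dihydroxy-6-methoxy-5-methylphenyl)methyl]-2,4,6-trihydroxy-5-methylphenyl}pentan-1-one (target)
Conditions: H2 (1 atm), 10% Pd/C, EtOAc, rt
Reagents that add atoms: none
Why: Hydrogenolysis of the three benzyl aryl ethers over Pd/C under neutral conditions, where the aryl ketones, deactivated by hydrogen bonding to the liberated ortho hydroxy groups, and the diarylmethane bridge are expected to remain intact.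

Compound list
1 | 2,4,6-trihydroxytoluene | Cc1c(O)cc(O)cc1O | starting material
2 | pentanoyl chloride | CCCCC(=O)Cl | starting material
3 | 1-(2,4,6-trihydroxy-3-methylphenyl)pentan-1-one | CCCCC(=O)c1c(O)cc(O)c(C)c1O | intermediate
4 | N-[(2,4,6-trihydroxy-3-methyl-5-pentanoylphenyl)methylidene]-N-methylmethanaminium chloride | CCCCC(=O)c1c(O)c(C)c(O)c(C=[N+](C)C)c1O.[Cl-] | intermediate (not isolated)
5 | 2,4,6-trihydroxy-3-methyl-5-pentanoylbenzaldehyde | CCCCC(=O)c1c(O)c(C)c(O)c(C=O)c1O | intermediate
6 | 2,4,6-tris(benzyloxy)-3-methyl-5-pentanoylbenzaldehyde | CCCCC(=O)c1c(OCc2ccccc2)c(C)c(OCc2ccccc2)c(C=O)c1OCc1ccccc1 | intermediate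
7 | Meldrum's acid (2,2-dimethyl-1,3-dioxane-4,6-dione) | CC1(C)OC(=O)CC(=O)O1 | starting material
8 | 5-{[2,4,6-tris(benzyloxy)-3-methyl-5-pentanoylphenyl]methylidene}-2,2-dimethyl-1,3-dioxane-4,6-dione | CCCCC(=O)c1c(OCc2ccccc2)c(C)c(OCc2ccccc2)c(C=C2C(=O)OC(C)(C)OC2=O)c1OCc1ccccc1 | intermediate (not isolated)
9 | 5-{[2,4,6-tris(benzyloxy)-3-methyl-5-pentanoylphenyl]methyl}-2,2-dimethyl-1,3-dioxane-4,6-dione | CCCCC(=O)c1c(OCc2ccccc2)c(C)c(OCc2ccccc2)c(CC2C(=O)OC(C)(C)OC2=O)c1OCc1ccccc1 | intermediate (not isolated)
10 | 3-[2,4,6-tris(benzyloxy)-3-methyl-5-pentanoylphenyl]propanoic acid | CCCCC(=O)c1c(OCc2ccccc2)c(C)c(OCc2ccccc2)c(CCC(=O)O)c1OCc1ccccc1 | intermediate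
11 | 1-ethoxyprop-1-yne | CCOC#CC | starting material
12 | 3-[2,4,6-tris(benzyloxy)-3-methyl-5-pentanoylphenyl]propanoyl chloride | CCCCC(=O)c1c(OCc2ccccc2)c(C)c(OCc2ccccc2)c(CCC(=O)Cl)c1OCc1ccccc1 | intermediate (not isolated)
13 | 3-[2,4,6-tris(benzyloxy)-3-methyl-5-pentanoylphenyl]prop-1-en-1-one (monoalkylketene) | CCCCC(=O)c1c(OCc2ccccc2)c(C)c(OCc2ccccc2)c(CC=C=O)c1OCc1ccccc1 | intermediate (not isolated)
14 | 4-{[2,4,6-tris(benzyloxy)-3-methyl-5-pentanoylphenyl]methyl}-3-ethoxy-2-methylcyclobut-2-en-1-one, racemic | CCCCC(=O)c1c(OCc2ccccc2)c(C)c(OCc2ccccc2)c(CC2C(=O)C(C)=C2OCC)c1OCc1ccccc1 | intermediate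
15 | 4-{[2,4,6-tris(benzyloxy)-3-methyl-5-pentanoylphenyl]methyl}-3-methoxy-2-methylcyclobut-2-en-1-one, racemic | CCCCC(=O)c1c(OCc2ccccc2)c(C)c(OCc2ccccc2)c(CC2C(=O)C(C)=C2OC)c1OCc1ccccc1 | intermediate
16 | ethynyltrimethylsilane | C#C[Si](C)(C)C | starting material
17 | lithium (trimethylsilyl)acetylide | [Li+].[C-]#C[Si](C)(C)C | intermediate (not isolated)
18 | lithium 2-(trimethylsilyl)ethynolate | [Li+].[O-]C#C[Si](C)(C)C | intermediate (not isolated)
19 | 1-(triisopropylsiloxy)-2-(trimethylsilyl)ethyne | CC(C)[Si](OC#C[Si](C)(C)C)(C(C)C)C(C)C | intermediate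
20 | (triisopropylsiloxy)ethyne | C#CO[Si](C(C)C)(C(C)C)C(C)C | intermediate
21 | 3-methoxy-2-methyl-5-aryl-penta-1,3-dien-1-one (aryl = 2,4,6-tris(benzyloxy)-3-methyl-5-pentanoylphenyl), vinylketene with the arylmethyl group trans to the ketene-bearing carbon, as expected from outward rotation | CCCCC(=O)c1c(OCc2ccccc2)c(C)c(OCc2ccccc2)c(C/C=C(OC)/C(C)=C=O)c1OCc1ccccc1 | intermediate (not isolated)
22 | 4-(1-methoxy-3-arylprop-1-en-1-yl)-4-methyl-3-(triisopropylsilyloxy)cyclobut-2-en-1-one, racemic, alkene geometry as in 21 | CCCCC(=O)c1c(OCc2ccccc2)c(C)c(OCc2ccccc2)c(C/C=C(OC)/C2(C)C(=O)C=C2O[Si](C(C)C)(C(C)C)C(C)C)c1OCc1ccccc1 | intermediate (not isolated)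
23 | 5-methoxy-4-methyl-3-(triisopropylsilyloxy)-7-arylhepta-1,3,5-trien-1-one, dienylketene with the methoxyvinyl group cis to the ketenyl CH | CCCCC(=O)c1c(OCc2ccccc2)c(C)c(OCc2ccccc2)c(C/C=C(OC)/C(C)=C(O[Si](C(C)C)(C(C)C)C(C)C)\C=C=O)c1OCc1ccccc1 | intermediate (not isolated)
24 | 6-(arylmethyl)-5-methoxy-4-methyl-3-(triisopropylsilyloxy)cyclohexa-2,4-dien-1-one, racemic | CCCCC(=O)c1c(OCc2ccccc2)c(C)c(OCc2ccccc2)c(CC2C(=O)C=C(O[Si](C(C)C)(C(C)C)C(C)C)C(C)=C2OC)c1OCc1ccccc1 | intermediate (not isolated)
25 | 1-{2,4,6-tris(benzyloxy)-3-[(2-hydroxy-6-methoxy-5-methyl-4-(triisopropylsilyloxy)phenyl)methyl]-5-methylphenyl}pentan-1-one | CCCCC(=O)c1c(OCc2ccccc2)c(C)c(OCc2ccccc2)c(Cc2c(O)cc(O[Si](C(C)C)(C(C)C)C(C)C)c(C)c2OC)c1OCc1ccccc1 | intermediate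
26 | 1-{2,4,6-tris(benzyloxy)-3-[(2,4-dihydroxy-6-methoxy-5-methylphenyl)methyl]-5-methylphenyl}pentan-1-one | CCCCC(=O)c1c(OCc2ccccc2)c(C)c(OCc2ccccc2)c(Cc2c(O)cc(O)c(C)c2OC)c1OCc1ccccc1 | intermediate
27 | 1-{2,4,6-tris(benzyloxy)-3-[(3-butanoyl-2,4-dihydroxy-6-methoxy-5-methylphenyl)methyl]-5-methylphenyl}pentan-1-one | CCCCC(=O)c1c(OCc2ccccc2)c(C)c(OCc2ccccc2)c(Cc2c(O)c(C(=O)CCC)c(O)c(C)c2OC)c1OCc1ccccc1 | intermediate
28 | 1-{3-[(3-butanoyl-2,4-dihydroxy-6-methoxy-5-methylphenyl)methyl]-2,4,6-trihydroxy-5-methylphenyl}pentan-1-one | CCCCC(=O)c1c(O)c(C)c(O)c(Cc2c(O)c(C(=O)CCC)c(O)c(C)c2OC)c1O | target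

Total step count: 12 (ten on the main line, two for the alkyne).
Longest linear sequence: 10 steps (steps 1 to 6, then 9 to 12).

Steps most likely to fail

1. Step 9. The vinylogous ester character of 15 may slow the electrocyclic opening. The temperature then needed could allow isomerisation of 20 to a silylketene, dimerisation of the vinylketene, or its capture by the product phenol. Irradiation at room temperature in place of heating would be the first adjustment. The fallback changes the bond construction and forms the methylene bridge last by known chemistry. It sets out from 3: a Mannich reaction (aqueous CH2O, Me2NH, EtOH, rt) at its single free ring carbon should give 1-{3-[(dimethylamino)methyl]-2,4,6-trihydroxy-5-methylphenyl}pentan-1-one F1. Heating F1 in dioxane with the purchased natural product aspidinol F2 should expel dimethylamine and generate the ring A ortho-quinone methide F3. F3 is captured by the only free ring carbon of F2, the one between its OH and OCH3 groups. The fallback returns to the route at 28.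

2. Step 8. Methoxide may attack the O–Si bond in competition with the C–Si bond, releasing the ynolate, and the volatile product may be lost on isolation. The fallback omits the C-desilylation and sets out from 19. Heating 19 with 15 under the conditions of step 9 should give the B3-trimethylsilyl analogue of 25, 1-{2,4,6-tris(benzyloxy)-3-[(2-hydroxy-6-methoxy-5-methyl-4-(triisopropylsilyloxy)-3-(trimethylsilyl)phenyl)methyl]-5-methylphenyl}pentan-1-one F4. Bu4NF in THF should then give the B3-trimethylsilyl resorcinol F5. CF3CO2H in CH2Cl2 at 0 °C should remove the aryl–SiMe3 group by ipso protonation of the electron-rich ring. The fallback returns to the route at 26.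

3. Step 6. Acid-catalysed solvolytic opening of the strained four-membered ring to an acyclic β-keto ester may compete with the alkoxy exchange. The fallback installs the methyl enol ether in the cycloaddition itself and sets out from 10. Chloroacetaldehyde dimethyl acetal with NaNH2 in liquid NH3 should give sodium methoxyethynide F6, and methylation with MeI should give 1-methoxyprop-1-yne F7. Acid 10 is activated as in step 5 to ketene 13, which is trapped with F7. The fallback returns to the route at 15.

Further compounds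
F1 | step 9 | 1-{3-[(dimethylamino)methyl]-2,4,6-trihydroxy-5-methylphenyl}pentan-1-one | CCCCC(=O)c1c(O)c(C)c(O)c(CN(C)C)c1O
F2 | step 9 | aspidinol, 1-(2,6-dihydroxy-4-methoxy-3-methylphenyl)butan-1-one (purchased partner) | CCCC(=O)c1c(O)c(C)c(OC)cc1O
F3 | step 9 | ring A ortho-quinone methide, 3,5-dihydroxy-4-methyl-6-methylidene-2-pentanoylcyclohexa-2,4-dien-1-one | CCCCC(=O)C1=C(O)C(C)=C(O)C(=C)C1=O
F4 | step 8 | 1-{2,4,6-tris(benzyloxy)-3-[(2-hydroxy-6-methoxy-5-methyl-4-(triisopropylsilyloxy)-3-(trimethylsilyl)phenyl)methyl]-5-methylphenyl}pentan-1-one | CCCCC(=O)c1c(OCc2ccccc2)c(C)c(OCc2ccccc2)c(Cc2c(O)c([Si](C)(C)C)c(O[Si](C(C)C)(C(C)C)C(C)C)c(C)c2OC)c1OCc1ccccc1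
F5 | step 8 | 1-{2,4,6-tris(benzyloxy)-3-[(2,4-dihydroxy-6-methoxy-5-methyl-3-(trimethylsilyl)phenyl)methyl]-5-methylphenyl}pentan-1-one | CCCCC(=O)c1c(OCc2ccccc2)c(C)c(OCc2ccccc2)c(Cc2c(O)c([Si](C)(C)C)c(O)c(C)c2OC)c1OCc1ccccc1
F6 | step 6 | sodium methoxyethynide | [Na+].[C-]#COC
F7 | step 6 | 1-methoxyprop-1-yne | COC#CC
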